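**Assumptions:** 2H-pyran-2-one, 2-bromoacrolein, 4-methylpent-4-enoic acid and 2-methylbut-2-ene are commercial. The two tartrate-modified γ-acyloxyallylboronates (Steps 2 and 9) are prepared separately as reagents and are not counted as route steps. The C1 configuration of the target is taken to be the axial (anomeric) acetate.

## Retrosynthetic overview
1. The C1-OAc/C3=C4 dihydropyran acetal and the free C10-OH are revealed last. The acid-labile dienyl acetal stays masked as an enol lactone until a final DIBAL reduction with Ac2O trapping, then desilylation.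
2. The C12–C15 side chain comes from a C4–CHO (by Pd formylation of C4–Br) through anti-selective α-acyloxyallylboration and prenyl cross-metathesis.
3. Key step: a photoredox decarboxylative radical macrocyclisation (9-endo conjugate addition onto a 3-alkenyl-2-pyranone) forms C4a–C5, closes the nine-membered ring, and sets C4a and C11a cis.
4. The cyclisation precursor comes from a C3-selective Suzuki coupling of 3,5-dibromo-2-pyranone with a vinyl boronate built from 2-bromoacrolein, a syn-allylboration that sets C9/C10, and an isoprenoid acid by cross-metathesis.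
5. Ring order: pyranone (preformed) → nine-membered ring (radical step) → dihydropyran acetal (last two steps).

## Route

**Step 1**
Reactants: 1, 2H-pyran-2-one
Product: 2, 3,5-dibromo-2H-pyran-2-one
Conditions: Br2 (2.3 equiv), CH2Cl2, 0 °C; then Et3N, 0 °C → rt
Reagents that add atoms: Br2, BrBr
Why: Bromination/dehydrobromination (addition–elimination) gives the dibromide; C3–Br is the more electrophilic site for Pd coupling. No stereocentres.

**Step 2**
Reactants: 3, 2-bromoacrolein
Product: 4, (3R,4S)-2-bromo-3-hydroxyhexa-1,5-dien-4-yl acetate (syn)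
Conditions: (Z)-γ-acetoxyallyl tartrate boronate (1.3 equiv), toluene, 4 Å MS, −78 °C, 12 h
Reagents that add atoms: (Z)-γ-acetoxyallylboronate of (S,S)-DIPT, `CC(=O)O/C=C\CB1O[C@H](C(=O)OC(C)C)[C@@H](C(=O)OC(C)C)O1` (tartrate enantiomer chosen to give 9S,10S)
Why: Proposed new method: Zimmerman–Traxler chair allylboration in which the Z-γ-OAc group sits axial, giving the syn relationship, and the tartrate auxiliary fixes the absolute configuration at C10 (aldehyde face) and C9 (reagent γ-carbon). The closest known reaction is Roush γ-alkoxyallylboration, here with an acyloxy group.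

**Step 3**
Reactants: 4
Product: 5, (3R,4S)-2-bromo-3-(triethylsilyloxy)hexa-1,5-dien-4-yl acetate
Conditions: TESOTf, 2,6-lutidine, CH2Cl2, −78 °C
Reagents that add atoms: TESOTf, `CC[Si](CC)(CC)OS(=O)(=O)C(F)(F)F`
Why: Silylation of the C10 alcohol prevents 1,2-acetyl migration under the basic conditions of later steps. The stereocentres are untouched.

**Step 4**
Reactants: 5; 6, 4-methylpent-4-enoic acid
Product: 7, (4E,6S,7R)-6-acetoxy-8-bromo-4-methyl-7-(triethylsilyloxy)nona-4,8-dienoic acid
Conditions: Hoveyda–Grubbs II (5 mol %), CH2Cl2, 40 °C, 3 equiv 6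
Reagents that add atoms: none (6 is a reactant; ethylene is lost)
Why: Cross-metathesis of the terminal vinyl with the 1,1-disubstituted alkene builds the trisubstituted C7=C8 bond (E-selective); the vinyl bromide and existing stereocentres are untouched.

**Step 5**
Reactants: 7
Product: 8, (4E,6S,7S)-6-acetoxy-4-methyl-8-(pinacolboryl)-7-(triethylsilyloxy)nona-4,8-dienoic acid
Conditions: B2pin2, PdCl2(dppf) (5 mol %), KOAc, dioxane, 80 °C
Reagents that add atoms: B2pin2, `CC1(C)OB(OC1(C)C)B1OC(C)(C)C(C)(C)O1`
Why: Miyaura borylation converts the vinyl bromide into the C11 nucleophile. The descriptor at C7 changes only because of CIP priorities; the spatial arrangement is unchanged.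

**Step 6**
Reactants: 2; 8
Product: 9, (4E,6S,7S)-6-acetoxy-8-(5-bromo-2-oxo-2H-pyran-3-yl)-4-methyl-7-(triethylsilyloxy)nona-4,8-dienoic acid
Conditions: Pd(PPh3)4 (10 mol %), K3PO4, THF/H2O, 50 °C
Reagents that add atoms: none
Why: Suzuki–Miyaura coupling occurs at the more reactive C3–Br and leaves C5–Br for the side chain. This is the cyclisation precursor.

**Step 7**
Reactants: 9
Product: 10, cis-fused 2-oxabicyclic enol lactone (4aS,9S,10S,11aS), C1 = O, 4-Br, 9-OAc, 10-OTES, 11-methylene
Conditions: [Ir{dF(CF3)ppy}2(dtbbpy)]PF6 (2 mol %), K2HPO4, DMF (2 mM, syringe-pump addition), blue LEDs, rt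
Reagents that add atoms: none (CO2 is lost; H is gained from the medium)
Why: Proposed new method: Ir(III)* oxidises the carboxylate, and the primary C5 radical adds 9-endo to C4 of the 3-alkenyl-pyranone, forming C4a–C5. Ir(II) then reduces the α-carbonyl/allylic radical to the dienolate, which is protonated at the α-carbon (C11a) anti to the new C4a–C5 bond, leaving C11=CH2 deconjugated. The tether forces the cis-ring fusion, and the C9/C10 centres direct the face at C4a. The closest known reactions are photoredox decarboxylative Giese addition and radical macrocyclisation.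

**Step 8**
Reactants: 10
Product: 11, enol lactone with 4-CHO
Conditions: Pd(PPh3)4 (5 mol %), CO (1 atm), Bu3SnH, toluene, 50 °C
Reagents that add atoms: carbon monoxide, `[C-]#[O+]`
Why: Pd-catalysed reductive carbonylation of the vinyl bromide (Stille formylation) installs C12 as a stable β-acyloxy enal; no stereocentre is formed.

**Step 9**
Reactants: 11
Product: 12, (12S,13R)-12-hydroxy-13-benzoyloxy-14-ene (C12–OH, C13–OBz, terminal vinyl)
Conditions: (E)-γ-benzoyloxyallyl tartrate boronate (2 equiv), toluene, 4 Å MS, −78 °C → −40 °C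
Reagents that add atoms: (E)-γ-benzoyloxyallylboronate of (S,S)-DIPT, `O=C(c1ccccc1)O/C=C/CB1O[C@H](C(=O)OC(C)C)[C@@H](C(=O)OC(C)C)O1` (enantiomer matched to the substrate)
Why: Proposed new method: the E-reagent reacts through a chair transition state to give the anti C12/C13 diol derivative, and the tartrate fixes C12 and C13, overriding the substrate bias. The closest known reaction is Roush γ-alkoxyallylboration with double stereodifferentiation.

**Step 10**
Reactants: 12; 13, 2-methylbut-2-ene
Product: 14, as 12 with the vinyl converted to CH=CMe2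
Conditions: Grubbs II (5 mol %), CH2Cl2, 40 °C, sealed tube, 20 equiv 13
Reagents that add atoms: none (13 is a reactant)
Why: Cross-metathesis prenylation selectively engages the terminal vinyl; the trisubstituted C7=C8 and the exocyclic 1,1-disubstituted alkene are unreactive. The stereocentres are untouched.

**Step 11**
Reactants: 14
Product: 15, C1-OAc, C12-OAc, C3=C4 enol ether with 10-OTES
Conditions: DIBAL-H (2.5 equiv), CH2Cl2, −78 °C, 1 h; then Ac2O, DMAP, pyridine, −78 → 0 °C
Reagents that add atoms: Ac2O, `CC(=O)OC(C)=O`
Why: The enol-lactone carbonyl is the most electrophilic ester, so it is reduced to the lactol alkoxide (the free C12 alkoxide consumes one equivalent of hydride). In situ acetylation gives the C1 acetal, with the axial (anomeric) acetate 1R preferred, and acetylates C12–OH. Both acetylations happen in one pot.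

**Step 12**
Reactants: 15
Product: 16, target
Conditions: HF·pyridine, excess pyridine, THF, 0 °C, 30 min
Reagents that add atoms: none
Why: Buffered fluoride removes the TES ether to reveal the C10 carbinol without touching the acetates, benzoate or the acid-labile acetal.

## Compound list
1 | 2H-pyran-2-one | `O=C1C=CC=CO1` | starting material
2 | 3,5-dibromo-2H-pyran-2-one | `O=C1OC=C(Br)C=C1Br` | intermediate
3 | 2-bromoacrolein | `C=C(Br)C=O` | starting material
4 | (3R,4S)-2-bromo-3-hydroxyhexa-1,5-dien-4-yl acetate | `C=C(Br)[C@H](O)[C@@H](OC(C)=O)C=C` | intermediate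
5 | TES ether of 4 | `C=C(Br)[C@H](O[Si](CC)(CC)CC)[C@@H](OC(C)=O)C=C` | intermediate
6 | 4-methylpent-4-enoic acid | `C=C(C)CCC(=O)O` | starting material
7 | (4E,6S,7R)-6-acetoxy-8-bromo-4-methyl-7-(TESO)nona-4,8-dienoic acid | `C=C(Br)[C@H](O[Si](CC)(CC)CC)[C@@H](OC(C)=O)/C=C(C)/CCC(=O)O` | intermediate
8 | vinyl-Bpin analogue of 7 | `C=C(B1OC(C)(C)C(C)(C)O1)[C@H](O[Si](CC)(CC)CC)[C@@H](OC(C)=O)/C=C(C)/CCC(=O)O` | intermediate
9 | 3-alkenyl-5-bromo-2-pyranone acid | `O=C1OC=C(Br)C=C1C(=C)[C@H](O[Si](CC)(CC)CC)[C@@H](OC(C)=O)/C=C(C)/CCC(=O)O` | intermediate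
10 | cis-fused macrocyclic 4-bromo enol lactone | `C=C1[C@H]2C(=O)OC=C(Br)[C@H]2CC/C(C)=C/[C@H](OC(C)=O)[C@H]1O[Si](CC)(CC)CC` | intermediate
11 | 4-formyl enol lactone | `C=C1[C@H]2C(=O)OC=C(C=O)[C@H]2CC/C(C)=C/[C@H](OC(C)=O)[C@H]1O[Si](CC)(CC)CC` | intermediate
12 | C12-OH, C13-OBz, 14-vinyl lactone | `C=C1[C@H]2C(=O)OC=C([C@H](O)[C@@H](C=C)OC(=O)c3ccccc3)[C@H]2CC/C(C)=C/[C@H](OC(C)=O)[C@H]1O[Si](CC)(CC)CC` | intermediate
13 | 2-methylbut-2-ene | `CC=C(C)C` | starting material
14 | prenyl analogue of 12 | `C=C1[C@H]2C(=O)OC=C([C@H](O)[C@@H](C=C(C)C)OC(=O)c3ccccc3)[C@H]2CC/C(C)=C/[C@H](OC(C)=O)[C@H]1O[Si](CC)(CC)CC` | intermediate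
15 | C1,C12-diacetate of 14 (lactol acetate), 10-OTES | `C=C1[C@H]2[C@@H](OC(C)=O)OC=C([C@H](OC(C)=O)[C@@H](C=C(C)C)OC(=O)c3ccccc3)[C@H]2CC/C(C)=C/[C@H](OC(C)=O)[C@H]1O[Si](CC)(CC)CC` | intermediate
16 | target | `C=C1[C@H]2[C@@H](OC(C)=O)OC=C([C@H](OC(C)=O)[C@@H](C=C(C)C)OC(=O)c3ccccc3)[C@H]2CC/C(C)=C/[C@H](OC(C)=O)[C@H]1O` | target

**Total steps: 12. Longest linear sequence: 11** (3 → 4 → 5 → 7 → 8 → 9 → 10 → 11 → 12 → 14 → 15 → 16).

## Three steps most likely to fail
1. **Step 7 (9-endo radical macrocyclisation).** The nine-membered ring may not close, and the radical could instead add at C6 of the pyranone or at the vinyl CH2, or be reduced uncyclised. Fallback: build the cis-fused bicycle first by a different route, then close the ring at C10–C11 by Nozaki–Hiyama–Kishi coupling of a C11 vinyl iodide with the C10 aldehyde.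
2. **Step 9 (and Step 2), the γ-acyloxyallylboration.** The acyloxy reagents may be unstable or unselective. Fallback: use established Roush γ-silyloxy or γ-PMB-oxyallylboronates, then swap protecting groups (PMB → Ac at C9; PMB → Bz at C13) before Step 11.
3. **Step 11 (DIBAL chemoselectivity).** DIBAL may attack the C9/C12 acetates or the benzoate, or benzoate may migrate from C13 to the C12 alkoxide. Fallback: reduce the enol lactone at the stage of Step 8/9, while C9, C12 and C13 are still silyl or PMB ethers, then install all esters in one global acylation at the end.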